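**Plan**

- Target 9 is 3,4,5-tribromo-2-(3,5-dibromo-2-methoxyphenoxy)phenol; it has no stereocentre.
- Enabling feature: on ring A the oxygen-bearing C1 has bromine at C2 (ortho) and C4 (para) and the diaryl ether oxygen at C6 (the other ortho carbon). This is the pattern that exhaustive bromination of a 2-aryloxycyclohexanone delivers.
- Retrosynthetic cuts, in order: the protecting group on the ring B oxygen; the O–CH3 bond on ring A; the two ring A C–Br bonds together with the aromaticity of ring A (back to a cyclohexanone); the C–O bond between the ring B phenol oxygen and the alpha carbon of that ketone; the three ring B C–Br bonds.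
- Forward order: ring B is bought as an aromatic catechol monoether and tribrominated. Ring A is bought as 2-chlorocyclohexanone and joined by O-alkylation. Ring A is then aromatized and dibrominated in one operation, O-methylated, and the ring B hydroxyl is unmasked.
- Stereochemistry: the only stereocentre on the route (C2 of ketone 4, racemic) is destroyed when ring A becomes aromatic.

Key step: step 3

Remark: the ring B hydroxyl is carried as an isopropyl ether. It tolerates Br2 and the HBr generated in steps 1 and 3 better than a benzyl ether would, and BCl3 removes it without touching the aryl methyl ether.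

**Step 1**
Reactants: 1 2-(propan-2-yloxy)phenol
Product: 2 2,3,4-tribromo-6-(propan-2-yloxy)phenol
Conditions: Br2 (3.05 equiv), AcOH, 15 → 45 °C, dark
Reagents that add atoms: bromine, BrBr
Why: Electrophilic aromatic bromination should take the three carbons activated by the two oxygens (para to OH, para to the isopropoxy group, ortho to OH), while the remaining carbon, ortho to the bulky isopropoxy group and only meta to the hydroxyl, is the least reactive and stays free at three equivalents, as in the direct trihalogenation of guaiacol to its 4,5,6-trihalide.

**Step 2**
Reactants: 2 2,3,4-tribromo-6-(propan-2-yloxy)phenol; 3 2-chlorocyclohexan-1-one (racemic)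
Product: 4 2-[2,3,4-tribromo-6-(propan-2-yloxy)phenoxy]cyclohexan-1-one (racemic)
Conditions: K2CO3 (1.5 equiv), 3 (1.5 equiv), DMF, 60 °C
Reagents that add atoms: none
Why: Williamson-type SN2 O-alkylation, in which the carbonyl group activates the adjacent C–Cl carbon enough for the doubly ortho-substituted, weakly basic phenoxide to displace chloride; the new stereocentre forms as a racemate and is erased in step 3.

**Step 3**
Reactants: 4 2-[2,3,4-tribromo-6-(propan-2-yloxy)phenoxy]cyclohexan-1-one (racemic)
Product: 7 2,4-dibromo-6-[2,3,4-tribromo-6-(propan-2-yloxy)phenoxy]phenol, via dibromoketone 5 (not isolated), via aryloxyphenol 6 (not isolated)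
Conditions: Br2 (4.1 equiv), glacial AcOH, 20 → 60 °C, dark
Reagents that add atoms: bromine, BrBr
Why: Acid-catalysed enolization and bromination at both alpha carbons give dibromoketone 5, whose C2 bromide (an alpha-bromo ether) and C6 bromide are lost as HBr to leave the 6-aryloxycyclohexa-2,4-dienone, which tautomerizes to phenol 6; the new hydroxyl then directs two electrophilic brominations to its free ortho and para carbons. The closest known reaction type is the halogenative aromatization of cyclohexanones and cyclohexenones to halophenols (halogenation followed by dehydrohalogenation), coupled here to ordinary phenol bromination. No ring is closed, since ring A only passes from the saturated to the aromatic level, and no stereocentre is created, the racemic centre of 4 being erased. The step needs both new C–Br bonds on ring A and none on ring B: the hydroxyl outranks the aryloxy oxygen (whose lone pairs are shared with the electron-poor ring B) as a director and its second ortho carbon is occupied, while ring B carries three bromines and a single C–H that already resisted bromine in step 1. Both carbons of ring B ortho to the ether oxygen are substituted, so no dibenzofuran can form, and the isopropyl ether should not be cleaved by the HBr generated at this temperature.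

**Step 4**
Reactants: 7 2,4-dibromo-6-[2,3,4-tribromo-6-(propan-2-yloxy)phenoxy]phenol
Product: 8 1,2,3-tribromo-4-(3,5-dibromo-2-methoxyphenoxy)-5-(propan-2-yloxy)benzene
Conditions: MeI (1.5 equiv), K2CO3 (1.5 equiv), acetone, 50 °C
Reagents that add atoms: iodomethane, CI
Why: Williamson O-methylation of the only free hydroxyl, an acidic 2,4-dibromophenol that is fully ionized by K2CO3 and, like other 2,6-disubstituted bromophenols, is alkylated cleanly by the unhindered electrophile.

**Step 5**
Reactants: 8 1,2,3-tribromo-4-(3,5-dibromo-2-methoxyphenoxy)-5-(propan-2-yloxy)benzene
Product: 9 3,4,5-tribromo-2-(3,5-dibromo-2-methoxyphenoxy)phenol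
Conditions: BCl3 (1 M in CH2Cl2, 3 equiv), CH2Cl2, −20 → 20 °C; then H2O
Reagents that add atoms: none
Why: Lewis-acid dealkylation of an aryl isopropyl ether, in which the secondary O–alkyl bond of the boron-complexed ether is cleaved by chloride far faster than the O–CH3 bond, so the methyl ether, the diaryl ether and the five C–Br bonds should remain.

**Compound list**
1 | 2-(propan-2-yloxy)phenol (2-isopropoxyphenol) | CC(C)Oc1ccccc1O | starting material
2 | 2,3,4-tribromo-6-(propan-2-yloxy)phenol | CC(C)Oc1cc(Br)c(Br)c(Br)c1O | intermediate
3 | 2-chlorocyclohexan-1-one (racemic) | O=C1CCCCC1Cl | starting material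
4 | 2-[2,3,4-tribromo-6-(propan-2-yloxy)phenoxy]cyclohexan-1-one (racemic) | O=C1CCCCC1Oc1c(OC(C)C)cc(Br)c(Br)c1Br | intermediate
5 | 2,6-dibromo-2-[2,3,4-tribromo-6-(propan-2-yloxy)phenoxy]cyclohexan-1-one (racemic, mixture of diastereomers) | O=C1C(Br)CCCC1(Br)Oc1c(OC(C)C)cc(Br)c(Br)c1Br | intermediate
6 | 2-[2,3,4-tribromo-6-(propan-2-yloxy)phenoxy]phenol | Oc1ccccc1Oc1c(OC(C)C)cc(Br)c(Br)c1Br | intermediate
7 | 2,4-dibromo-6-[2,3,4-tribromo-6-(propan-2-yloxy)phenoxy]phenol | Oc1c(Br)cc(Br)cc1Oc1c(OC(C)C)cc(Br)c(Br)c1Br | intermediate
8 | 1,2,3-tribromo-4-(3,5-dibromo-2-methoxyphenoxy)-5-(propan-2-yloxy)benzene | COc1c(Br)cc(Br)cc1Oc1c(OC(C)C)cc(Br)c(Br)c1Br | intermediate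
9 | 3,4,5-tribromo-2-(3,5-dibromo-2-methoxyphenoxy)phenol | COc1c(Br)cc(Br)cc1Oc1c(O)cc(Br)c(Br)c1Br | target

**Step count**
Total steps: 5. Longest linear sequence: 5 steps (1 → 2 → 4 → 7 → 8 → 9).

**Steps most likely to fail**

Step 3. The cascade may stall at alpha-bromoketones that do not lose HBr. The aryloxy group may be lost by solvolysis at the alpha-bromo ether stage, especially if water is present. Excess bromine may attack the last C–H of ring B. The fallback sets out from 4 and separates oxidation from halogenation. Catalytic I2 (20 mol %) in DMSO at about 100 °C, a known oxidative aromatization of cyclohexanones in which DMSO is the terminal oxidant, should give aryloxyphenol 6, this time isolated. Ortho/para dibromination of 6 with NBS (2.05 equiv) in MeCN at 0 → 20 °C then returns to the route at 7. This path makes no compound outside the compound list (F0: none).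

Step 2. Displacement by the hindered, weakly nucleophilic phenoxide may be slow, so that base-induced self-condensation or Favorskii-type decomposition of the chloroketone takes over. The fallback sets out from 2 and builds the same C–O bond on an epoxide. Heating 2 with cyclohexene oxide and K2CO3 in DMF at about 110 °C should open the epoxide anti to give rac-(1R,2R)-2-[2,3,4-tribromo-6-(propan-2-yloxy)phenoxy]cyclohexan-1-ol F1. Oxidation of this secondary alcohol with Dess–Martin periodinane in CH2Cl2 returns to the route at 4.

Step 1. Bromine may leak to the carbon ortho to the isopropoxy group, or the reaction may stop short of or run past the tribromide, giving regioisomers that are hard to separate. The fallback sets out from 1 and places the bromines in two directed stages.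
- Acetylation (Ac2O, pyridine) gives 2-(propan-2-yloxy)phenyl acetate F2.
- One equivalent of NBS in MeCN should brominate para to the isopropoxy group, the acetoxy group being a much weaker director, to give 5-bromo-2-(propan-2-yloxy)phenyl acetate F3.
- Methanolysis (K2CO3, MeOH) gives 5-bromo-2-(propan-2-yloxy)phenol F4.
- Br2 (2 equiv) in AcOH then enters ortho and para to the free hydroxyl and returns to the route at 2.

**Further compounds**
F0 | step 3 | none | none
F1 | step 2 | rac-(1R,2R)-2-[2,3,4-tribromo-6-(propan-2-yloxy)phenoxy]cyclohexan-1-ol (trans, racemic; one enantiomer drawn) | O[C@@H]1CCCC[C@H]1Oc1c(OC(C)C)cc(Br)c(Br)c1Br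
F2 | step 1 | 2-(propan-2-yloxy)phenyl acetate | CC(=O)Oc1ccccc1OC(C)C
F3 | step 1 | 5-bromo-2-(propan-2-yloxy)phenyl acetate | CC(=O)Oc1cc(Br)ccc1OC(C)C
F4 | step 1 | 5-bromo-2-(propan-2-yloxy)phenol | Oc1cc(Br)ccc1OC(C)C
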